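**Plan**
1. Retrosynthesis: the two benzyl ethers on the catechol are removed last; the bond between C1 of the 3,4-dimethoxyphenyl ring and the benzylic CH2 on lactone C3 is cut next (aryl-rhodium 1,4-addition to an exocyclic C3=CH2); then the C3=CH2 carbon (from formaldehyde), the lactone C5–O bond (ester reduction and lactonisation), and finally the C4 side chain back to a Stobbe alkylidene succinate.
2. Forward: Stobbe condensation builds the carbon chain, asymmetric hydrogenation sets C4, ester reduction closes the γ-butyrolactone (the only ring made), α-methylenation installs C3=CH2, the dimethoxyphenyl ring is joined, and hydrogenolysis frees the catechol.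
3. Enabling feature: the benzylic CH2 on C3 is β to the lactone carbonyl C2, so as an exocyclic methylene it is the electrophilic terminus of an α-methylene-γ-butyrolactone; C3–H is the only acidic stereogenic C–H, and 3,4-trans is the thermodynamic arrangement on the five-membered ring.
4. Stereochemistry: C4 (R) comes from Rh/(S,S)-Et-DuPhos hydrogenation; C3 (R) comes from base equilibration of both C3 epimers under control of C4 (stereoconvergent).

Key step: step 5

Remark: the (R) sense of induction in step 2 is assigned by analogy with other Stobbe half-esters reduced with this ligand family; if it proves opposite, the (R,R)-ligand is used and nothing else changes.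

Step 1
Reactants: 1 3,4-bis(benzyloxy)benzaldehyde; 2 dimethyl succinate
Product: 3 (E)-4-[3,4-bis(benzyloxy)phenyl]-3-(methoxycarbonyl)but-3-enoic acid
Conditions: NaOMe (2 equiv), MeOH, reflux; then aq. HCl
Reagents that add atoms: none
Why: Stobbe condensation, in which the succinate enolate adds to the aldehyde, the aldolate lactonises to a paraconate and E1cB ring opening gives the (E)-alkylidene half-ester as its carboxylate, which drives the reaction and differentiates the two carboxyl groups.

Step 2
Reactants: 3 (E)-4-[3,4-bis(benzyloxy)phenyl]-3-(methoxycarbonyl)but-3-enoic acid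
Product: 4 (R)-4-[3,4-bis(benzyloxy)phenyl]-3-(methoxycarbonyl)butanoic acid
Conditions: H2 (5 bar), [Rh(cod)((S,S)-Et-DuPhos)]OTf (0.5 mol%), NaOMe (10 mol%), MeOH, rt
Reagents that add atoms: none
Why: Rhodium-catalysed asymmetric hydrogenation of an itaconate-type Stobbe half-ester, in which the carboxylate-chelated olefin binds the C2-symmetric bisphospholane complex through one enantioface so that H2 should be delivered to give the (R) centre (the future C4), while the benzyl ethers are inert to the homogeneous catalyst.

Step 3
Reactants: 4 (R)-4-[3,4-bis(benzyloxy)phenyl]-3-(methoxycarbonyl)butanoic acid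
Product: 6 (R)-4-[3,4-bis(benzyloxy)benzyl]dihydrofuran-2(3H)-one, via hydroxy acid 5 (not isolated)
Conditions: KOH (1 equiv), EtOH; CaCl2, NaBH4, EtOH, 0 °C to rt; then 2 M HCl, rt
Reagents that add atoms: none
Why: Chemoselective calcium borohydride reduction of the ester beside the unreactive potassium carboxylate, followed by acid-promoted γ-lactonisation (5-exo-trig acyl substitution), places the carbonyl on the former CH2CO2H arm and leaves the stereocentre, which takes no part, unchanged.

Step 4
Reactants: 6 (R)-4-[3,4-bis(benzyloxy)benzyl]dihydrofuran-2(3H)-one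
Product: 8 (R)-4-[3,4-bis(benzyloxy)benzyl]-3-methylenedihydrofuran-2(3H)-one, via sodium formyl enolate 7 (not isolated)
Conditions: NaH, HCO2Et, cat. EtOH, THF, 0 °C to rt; volatiles removed; then (CH2O)n, THF, 65 °C
Reagents that add atoms: paraformaldehyde (as formaldehyde), C=O
Why: Claisen formylation of the lactone at C3, then aldol addition of the formyl enolate to formaldehyde, O-formyl transfer (retro-Claisen) and E1cB loss of formate, is the established α-formyl-lactone route to α-methylene-γ-butyrolactones and does not involve the C4 centre.

Step 5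
Reactants: 8 (R)-4-[3,4-bis(benzyloxy)benzyl]-3-methylenedihydrofuran-2(3H)-one; 9 3,4-dimethoxyphenylboronic acid (2 equiv)
Product: 11 (3R,4R)-4-[3,4-bis(benzyloxy)benzyl]-3-(3,4-dimethoxybenzyl)dihydrofuran-2(3H)-one, via cis C3 epimer 10 (not isolated)
Conditions: [Rh(cod)OH]2 (2.5 mol%), dioxane/H2O 10:1, 50 °C; crude product, then DBU (0.3 equiv), PhMe, 80 °C
Reagents that add atoms: none
Why: Transmetalation of 9 to the Rh(I) hydroxide gives an aryl-rhodium species that inserts the exocyclic C3=CH2 of 8, with the aryl group going to the unsubstituted CH2 terminus and rhodium to C3 as an oxa-π-allyl (rhodium enolate), which water protonates to release the saturated lactone and regenerate Rh–OH. The closest known reaction type is the Hayashi–Miyaura rhodium-catalysed 1,4-addition of arylboronic acids to α-substituted acrylates and itaconates with subsequent protonation. No ring is closed. The new C3 stereocentre is not left to the kinetic protonation, which is expected to place H anti to the C4 substituent and so favour the cis epimer 10; instead DBU reversibly enolises C3, the only acidic stereogenic C–H, so that both epimers should converge on the 3,4-trans (3R,4R) lactone, in which the two benzyl groups avoid each other on the five-membered ring, while the non-acidic C4 centre is untouched. The step needs 1,4- rather than 1,2-addition and must avoid β-hydride elimination to an arylidene lactone and migration of the exocyclic alkene into the ring, which would erase C4; conjugation of the terminal CH2 with the lactone carbonyl, fast protonolysis in aqueous dioxane under base-free Rh–OH conditions, and addition of DBU only after the alkene has been consumed should secure this.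

Step 6
Reactants: 11 (3R,4R)-4-[3,4-bis(benzyloxy)benzyl]-3-(3,4-dimethoxybenzyl)dihydrofuran-2(3H)-one
Product: 12 (3R,4R)-4-(3,4-dihydroxybenzyl)-3-(3,4-dimethoxybenzyl)dihydrofuran-2(3H)-one
Conditions: H2 (1 atm), 10% Pd/C, EtOAc/MeOH, rt; filtration under argon
Reagents that add atoms: none
Why: Palladium-catalysed hydrogenolysis cleaves both benzylic C–O bonds of the aryl benzyl ethers under neutral conditions that should leave the lactone, the methyl ethers and both stereocentres untouched.

**Compound list**
1 | 3,4-bis(benzyloxy)benzaldehyde | O=Cc1ccc(OCc2ccccc2)c(OCc2ccccc2)c1 | starting material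
2 | dimethyl succinate | COC(=O)CCC(=O)OC | starting material
3 | (E)-4-[3,4-bis(benzyloxy)phenyl]-3-(methoxycarbonyl)but-3-enoic acid | COC(=O)/C(CC(=O)O)=C/c1ccc(OCc2ccccc2)c(OCc2ccccc2)c1 | intermediate
4 | (R)-4-[3,4-bis(benzyloxy)phenyl]-3-(methoxycarbonyl)butanoic acid | OC(=O)C[C@@H](Cc1ccc(OCc2ccccc2)c(OCc2ccccc2)c1)C(=O)OC | intermediate
5 | (R)-3-[3,4-bis(benzyloxy)benzyl]-4-hydroxybutanoic acid | OC(=O)C[C@@H](Cc1ccc(OCc2ccccc2)c(OCc2ccccc2)c1)CO | intermediate (not isolated)
6 | (R)-4-[3,4-bis(benzyloxy)benzyl]dihydrofuran-2(3H)-one | O=C1C[C@@H](Cc2ccc(OCc3ccccc3)c(OCc3ccccc3)c2)CO1 | intermediate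
7 | sodium enolate of (R)-4-[3,4-bis(benzyloxy)benzyl]-3-formyldihydrofuran-2(3H)-one (enolate geometry not defined) | [Na+].[O-]C=C1C(=O)OC[C@@H]1Cc1ccc(OCc2ccccc2)c(OCc2ccccc2)c1 | intermediate (not isolated)
8 | (R)-4-[3,4-bis(benzyloxy)benzyl]-3-methylenedihydrofuran-2(3H)-one | C=C1C(=O)OC[C@@H]1Cc1ccc(OCc2ccccc2)c(OCc2ccccc2)c1 | intermediate
9 | 3,4-dimethoxyphenylboronic acid | COc1ccc(B(O)O)cc1OC | starting material
10 | (3S,4R)-4-[3,4-bis(benzyloxy)benzyl]-3-(3,4-dimethoxybenzyl)dihydrofuran-2(3H)-one (cis) | COc1ccc(C[C@@H]2C(=O)OC[C@@H]2Cc2ccc(OCc3ccccc3)c(OCc3ccccc3)c2)cc1OC | intermediate (not isolated)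
11 | (3R,4R)-4-[3,4-bis(benzyloxy)benzyl]-3-(3,4-dimethoxybenzyl)dihydrofuran-2(3H)-one (trans) | COc1ccc(C[C@H]2C(=O)OC[C@@H]2Cc2ccc(OCc3ccccc3)c(OCc3ccccc3)c2)cc1OC | intermediate
12 | (3R,4R)-4-(3,4-dihydroxybenzyl)-3-(3,4-dimethoxybenzyl)dihydrofuran-2(3H)-one | COc1ccc(C[C@H]2C(=O)OC[C@@H]2Cc2ccc(O)c(O)c2)cc1OC | target

**Summary**
Total step count: 6. Longest linear sequence: 6 steps (1 to 12); the boronic acid 9 enters convergently in step 5.

**Steps most likely to fail**

Step 5. The equilibration may not converge fully on the trans epimer. The rhodium enolate may undergo β-hydride elimination instead of protonolysis. The exocyclic alkene may migrate into the ring before arylation, with loss of the C4 centre. The electron-rich boronic acid may protodeboronate. The fallback sets out from 6 and returns at 11: the lithium enolate of 6 (LiHMDS, THF, −78 °C) is alkylated with commercial 3,4-dimethoxybenzyl bromide, which should enter anti to the C4 substituent and give the trans lactone 11 directly. This fallback makes no compound outside the list (F0).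

Step 4. Formyl transfer and elimination may stall. Base may shift the new alkene into the ring, erasing C4. Alkoxide may add to the acrylate-type product, or the product may oligomerise. The fallback sets out from 6 and returns at 8. Deprotonation with LDA (THF, −78 °C) and a Mannich reaction with Eschenmoser's salt should give trans (3S,4R)-4-[3,4-bis(benzyloxy)benzyl]-3-[(dimethylamino)methyl]dihydrofuran-2(3H)-one F1. Quaternisation with MeI in MeOH should give the trimethylammonium iodide of that Mannich base F2. Mild elimination with aqueous NaHCO3/CH2Cl2 should then give 8 without a strong base being present.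

Step 2. The enantioface discrimination may be insufficient, or the catalyst may be inhibited by trace impurities from the Stobbe step. The fallback sets out from 3 and returns at 4. Hydrogenation with an achiral cationic catalyst ([Rh(nbd)(dppb)]BF4, H2, MeOH), which spares the benzyl ethers, should give racemic 4-[3,4-bis(benzyloxy)phenyl]-3-(methoxycarbonyl)butanoic acid F3. Classical resolution by fractional crystallisation with 1-phenylethylamine, in the enantiomer whose salt with the (R) acid is the less soluble one, should give 1-phenylethylammonium (R)-4-[3,4-bis(benzyloxy)phenyl]-3-(methoxycarbonyl)butanoate F4. Acidification with aqueous HCl returns 4.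

**Further compounds**
F0 | step 5 | none | none
F1 | step 4 | (3S,4R)-4-[3,4-bis(benzyloxy)benzyl]-3-[(dimethylamino)methyl]dihydrofuran-2(3H)-one | CN(C)C[C@H]1C(=O)OC[C@@H]1Cc1ccc(OCc2ccccc2)c(OCc2ccccc2)c1
F2 | step 4 | [(3S,4R)-4-[3,4-bis(benzyloxy)benzyl]-2-oxotetrahydrofuran-3-yl]methyl-trimethylammonium iodide | C[N+](C)(C)C[C@H]1C(=O)OC[C@@H]1Cc1ccc(OCc2ccccc2)c(OCc2ccccc2)c1.[I-]
F3 | step 2 | racemic 4-[3,4-bis(benzyloxy)phenyl]-3-(methoxycarbonyl)butanoic acid | OC(=O)CC(Cc1ccc(OCc2ccccc2)c(OCc2ccccc2)c1)C(=O)OC
F4 | step 2 | 1-phenylethylammonium (R)-4-[3,4-bis(benzyloxy)phenyl]-3-(methoxycarbonyl)butanoate (one amine enantiomer, drawn without its configuration) | CC([NH3+])c1ccccc1.[O-]C(=O)C[C@@H](Cc1ccc(OCc2ccccc2)c(OCc2ccccc2)c1)C(=O)OC
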